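All runs are calculated on assumed constants; noise was put on by code.

Litre for litre of the first phase, the flask held 1.0 M of starting material against 1.30 M of reagent in the second phase, so I took starting material as the limiting reagent and wrote its balance.

| setting | amber | ochre | flask |
|---|---|---|---|
| starting material | 1 M | 1 M | 1.0 M |
| reagent in the second phase | 0.87 M | 2 M | 1.30 M |
| protic impurity | 0.30 M | 0.30 M | 0.300 M |
| remark | run made earlier | run made earlier |  |
| time |  |  | 15 h |
| volume of the second phase over the first |  |  | 2.0 |

| run | time / h | target / % |
|---|---|---|
| amber | 2.00 | 13.9 |
| amber | 4.00 | 16.0 |
| amber | 6.00 | 17.3 |
| amber | 8.00 | 17.9 |
| amber | 10.0 | 19.0 |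
| amber | 12.0 | 18.9 |
| ochre | 0.833 | 17.9 |
| ochre | 2.50 | 28.7 |
| ochre | 4.00 | 26.5 |
| ochre | 6.00 | 28.7 |
| ochre | 10.0 | 28.7 |
| ochre | 12.0 | 29.3 |

(each reading ± 1 percentage point)

- a species is counted by the starting material in it: one self-condensation product counts as two
- in the second phase: reagent in the second phase; everything else is in the first
- charges count per volume of the first phase; a concentration in a rate is the amount of a species over the volume of its own phase; every rate counts per litre of the first phase
- what may be going on: reagent in the reaction phase <-> reagent in the second phase; 2 starting material -> self-condensation product; starting material + protic impurity -> quenched substrate; starting material + reagent in the reaction phase -> target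
- the earlier runs hold the two phases in the same ratio of volumes as the flask asked about

- Wednesday's: doubling the amount of reagent in the second phase, all else as stated
- Monday's: doubling the transfer coefficient of the reagent in the second phase, all else as stated

- amount of target at 15 h, in percent of the starting material charged
- the change that raises the amount of target at 15 h, in percent of the starting material charged most ("none" if none brings more than 2 percentage points) (Wednesday's / Monday's / none)
- amount of target at 15 h, in percent of the starting material charged, after Wednesday's

The runs formed a ladder of times. On the first rung, the ochre run had reached 28.7 % of target by 2.50 h. On the next, the amber run crept to 19.0 % by 10.0 h. Amber's last reading meant 0.189 M of reagent used out of 0.87 M charged, so its plateau was not a shortage of reagent. The last rung, 15 h, lay beyond both, so I reckoned a share of substrate, not a time.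

My quantity for the flask was x = 0.130 M, 0.1 times the reagent charge, a factor I read off the amber and ochre readings: the capture width, the c(starting material) at which reagent in the reaction phase and self-condensation use up starting material equally fast. I counted the protic impurity as taking its charge, leaving S = 0.700 M. Each small loss at concentration c then gives target the share x/(x + c), and summing gives target = x·ln(1 + S/x). With that factor the expression returned 19.2 % for amber and 30.1 % for ochre, beside last readings of 18.9 % and 29.3 %; this is a fit to those runs, not a check on it. For the flask it gave 24.1 %, and with x doubled by Wednesday's, 34.0 %.

The forecast, holding that “the yield is set by competition for substrate”, said 24 % for the flask, named Wednesday's as the better change and gave 33.5 % after it, which is less than my doubled figure.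

The flask gave 23.3 %, and 32.4 % after Wednesday's, which gained 9.1 percentage points against 2.7 points for Monday's.

    reagent in the reaction phase ⇌ reagent in the second phase, rate k1*([reagent in the reaction phase] - [reagent in the second phase]/K1) per volume of the first phase (partition coefficient = 13.0, kL = 9.20 h⁻¹)
    2 starting material → self-condensation product (k = 1.30 M⁻¹ h⁻¹)
    starting material + protic impurity → quenched substrate (k = 5.50 M⁻¹ h⁻¹)
    starting material + reagent in the reaction phase → target (k = 16.0 M⁻¹ h⁻¹)

The neighbouring flask held 2.5 M of starting material and the same reagent charge, so x stayed 0.130 M while S rose to 2.20 M. The balance gave 15.0 % of its charge. That flask put 74.4 % into self-condensation product and gave 13.7 % of target.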